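**Retrosynthetic overview**

- The target is the 5',6'-dibenzoate of a 1',4'-diaryl-2',3',5',6'-tetraoxybenzene. It is traced back through hydrogenolysis of four benzyl ethers, dibenzoylation of a catechol and MOM cleavage to the hexasubstituted phenol 15.
- The feature that carries the plan: central-ring carbons C1'(aryl)–C2'(O)–C3'(O)–C4'(aryl)–C5'(O) are C6–C5–C4–C3–C2 of a 3,6-diaryl-4,5-dioxy-2-pyrone. Only the ring oxygen O1 has to be exchanged for the sixth, oxygen-bearing carbon C6'.
- Key disconnection: bonds C6'–C5' and C6'=C1'. A lithiated (methoxymethoxy)methylphosphonate acylates the lactone carbonyl of pyrone 10, the ring opens, and intramolecular Horner–Wadsworth–Emmons olefination closes the benzene ring.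
- Pyrone 10 comes from α-benzyloxy ketone 8 (C5, C6, O1) and active arylmalonate 5 (C2–C4) by cyclocondensation, then O-benzylation. Ketone 8 is a Weinreb ketone synthesis product; malonate 5 comes from the arylacetic acid by carboxylation.
- Ring order: pyranone ring (step 4), then central benzene ring (step 7). The outer aryl and benzoyl rings are purchased.

Key step: step 7

Remark: the target has no stereocentre and its biaryl axes are not configurationally stable, so only regiocontrol is needed; compounds 1, 6, 7 and 11 are taken as purchased.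

**Route**

Step 1
Reactants: 1 2-[4-(benzyloxy)phenyl]acetic acid
Product: 3 2-[4-(benzyloxy)phenyl]propanedioic acid, via dilithium enediolate 2 (not isolated)
Conditions: LiN(iPr)2 (2.2 equiv, commercial solution), THF, −78 → 0 °C; CO2, −78 °C → rt; 1 M HCl, 0 °C
Reagents that add atoms: carbon dioxide, O=C=O
Why: Ivanov-type carboxylation: double deprotonation gives the enediolate 2, which is carboxylated at carbon by CO2, and cold acidification should release the arylmalonic acid without decarboxylation.

Step 2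
Reactants: 3 2-[4-(benzyloxy)phenyl]propanedioic acid
Product: 5 bis(2,4,6-trichlorophenyl) 2-[4-(benzyloxy)phenyl]propanedioate, via arylmalonyl dichloride 4 (not isolated)
Conditions: (COCl)2 (2.2 equiv), DMF (cat.), CH2Cl2, 0 °C → rt; then 2,4,6-trichlorophenol (2.0 equiv), rt
Reagents that add atoms: 2,4,6-trichlorophenol, Oc1c(Cl)cc(Cl)cc1Cl
Why: Vilsmeier-catalysed acid chloride formation followed by esterification with the acidic phenol should give the active malonate at room temperature, so the decarboxylation-prone diacid is never heated.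

Step 3
Reactants: 6 2-(benzyloxy)-N-methoxy-N-methylacetamide; 7 [4-(benzyloxy)phenyl]magnesium bromide
Product: 8 2-(benzyloxy)-1-[4-(benzyloxy)phenyl]ethan-1-one
Conditions: THF, 0 °C → rt; 1 M HCl
Reagents that add atoms: none
Why: Weinreb ketone synthesis: the N-methoxy-N-methylamide takes up one equivalent of the aryl Grignard reagent and releases the ketone only on acidic work-up, so over-addition is excluded.

Step 4
Reactants: 5 bis(2,4,6-trichlorophenyl) 2-[4-(benzyloxy)phenyl]propanedioate; 8 2-(benzyloxy)-1-[4-(benzyloxy)phenyl]ethan-1-one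
Product: 9 5-(benzyloxy)-3,6-bis[4-(benzyloxy)phenyl]-4-hydroxy-2H-pyran-2-one
Conditions: Ph2O, 200 °C, N2, 30 min
Reagents that add atoms: none
Why: Kappe–Ziegler cyclocondensation of an active malonate with an enolisable ketone: thermal loss of trichlorophenol gives an acylketene equivalent that acylates the enol of 8 at its only enolisable carbon, and the enol oxygen then lactonises onto the second active ester, which fixes the pattern 3-aryl, 4-hydroxy, 5-benzyloxy, 6-aryl.

Step 5
Reactants: 9 5-(benzyloxy)-3,6-bis[4-(benzyloxy)phenyl]-4-hydroxy-2H-pyran-2-one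
Product: 10 4,5-bis(benzyloxy)-3,6-bis[4-(benzyloxy)phenyl]-2H-pyran-2-one
Conditions: BnBr (1.2 equiv), K2CO3, DMF, 40 °C
Reagents that add atoms: benzyl bromide, BrCc1ccccc1
Why: Williamson-type O-alkylation of the acidic vinylogous acid; C3 is blocked by its aryl group and the conjugated 2-pyrone form is preferred, so the 4-benzyl ether should be the main product.

Step 6
Reactants: 11 diethyl (hydroxymethyl)phosphonate
Product: 12 diethyl [(methoxymethoxy)methyl]phosphonate
Conditions: MOMCl (1.3 equiv), iPr2NEt, CH2Cl2, 0 °C → rt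
Reagents that add atoms: chloromethyl methyl ether, COCCl
Why: MOM protection of a primary alcohol by O-alkylation with an α-chloro ether and a hindered amine base, giving an acetal that is inert to strong base in step 7.

Step 7
Reactants: 10 4,5-bis(benzyloxy)-3,6-bis[4-(benzyloxy)phenyl]-2H-pyran-2-one; 12 diethyl [(methoxymethoxy)methyl]phosphonate
Product: 15 3,4-bis(benzyloxy)-2,5-bis[4-(benzyloxy)phenyl]-6-(methoxymethoxy)phenol, via lithiated phosphonate 13 (not isolated), via ring-opened dilithium ketophosphonate 14 (not isolated)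
Conditions: 12 (2.2 equiv), LiN(iPr)2 (2.2 equiv), THF, −78 °C; then 10, −78 °C → rt, then 50 °C; aq. NH4Cl
Reagents that add atoms: none
Why: Proposed new method: carbanion 13 should add to the lactone carbonyl C2 of 10 and the adduct should collapse with C2–O1 cleavage to a β-ketophosphonate whose released oxygen is part of a C6 dienolate, after which a second equivalent of 13 removes the proton on the carbon flanked by phosphorus, the OMOM group and the new ketone to give dianion 14. The phosphonate-stabilised carbon of 14 should then close onto C6 in a 6-(enolendo)-exo-trig aldol-type addition (equally a disrotatory six-electron closure of the oxido-triene), and loss of lithium diethyl phosphate from the β-oxido phosphonate delivers the ring at the aromatic phenoxide level, which makes the sequence irreversible. The closest known reaction type is the conversion of enol lactones into cyclohexenones by lithiated methylphosphonates (lactone acylation, then intramolecular Horner–Wadsworth–Emmons olefination); new here are the α-alkoxy carbanion and the fully substituted 2-pyrone. No stereocentre is formed. The step needs 1,2-addition at C2 instead of 1,6-addition at C6 or addition–elimination at C4, and it needs C2 and C5 to stay cis across C3=C4: the hard oxygen-substituted lithium carbanion at −78 °C, the aryl group on C6 and the two donor benzyloxy groups at C4 and C5 favour carbonyl attack, and the cis geometry is inherited from the ring, while an isomerised dienolate can rotate back within the delocalised anion before the irreversible closure. If the dianion closes slowly, one equivalent of t-BuOH should open the monoanion pathway (protonation at C5, olefination of the C6 ketone, tautomerisation of the 4H-cyclohexadienone to the phenol).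

Step 8
Reactants: 15 3,4-bis(benzyloxy)-2,5-bis[4-(benzyloxy)phenyl]-6-(methoxymethoxy)phenol
Product: 16 4,5-bis(benzyloxy)-3,6-bis[4-(benzyloxy)phenyl]benzene-1,2-diol
Conditions: conc. HCl (cat.), MeOH/THF, 45 °C, Ar
Reagents that add atoms: none
Why: Acid-catalysed acetal exchange (MOM cleavage) with methanol as acceptor; benzyl ethers are inert, and argon protects the electron-rich catechol from autoxidation.

Step 9
Reactants: 16 4,5-bis(benzyloxy)-3,6-bis[4-(benzyloxy)phenyl]benzene-1,2-diol
Product: 17 4,5-bis(benzyloxy)-3,6-bis[4-(benzyloxy)phenyl]-1,2-phenylene dibenzoate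
Conditions: BzCl (2.5 equiv), Et3N, DMAP (cat.), CH2Cl2, 0 °C → rt, Ar
Reagents that add atoms: benzoyl chloride, O=C(Cl)c1ccccc1
Why: DMAP-catalysed acylation of both phenolic hydroxyls with an acid chloride; the fully substituted product is no longer oxidation-prone.

Step 10
Reactants: 17 4,5-bis(benzyloxy)-3,6-bis[4-(benzyloxy)phenyl]-1,2-phenylene dibenzoate
Product: 18 4,5-dihydroxy-3,6-bis(4-hydroxyphenyl)-1,2-phenylene dibenzoate
Conditions: H2 (1 atm), 10% Pd/C, EtOAc/THF, rt
Reagents that add atoms: none
Why: Catalytic hydrogenolysis of the four O-benzyl groups; aryl benzoates are not cleaved, and acyl migration is excluded because each benzoate is separated from the freed ring hydroxyls by an aryl-bearing carbon.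

**Compound list**

1 | 2-[4-(benzyloxy)phenyl]acetic acid | OC(=O)Cc1ccc(OCc2ccccc2)cc1 | starting material
2 | dilithium 2-[4-(benzyloxy)phenyl]ethene-1,1-diolate (enediolate of 1, not isolated) | [Li+].[Li+].[O-]C([O-])=Cc1ccc(OCc2ccccc2)cc1 | intermediate
3 | 2-[4-(benzyloxy)phenyl]propanedioic acid | OC(=O)C(C(=O)O)c1ccc(OCc2ccccc2)cc1 | intermediate
4 | 2-[4-(benzyloxy)phenyl]propanedioyl dichloride (not isolated) | O=C(Cl)C(C(=O)Cl)c1ccc(OCc2ccccc2)cc1 | intermediate
5 | bis(2,4,6-trichlorophenyl) 2-[4-(benzyloxy)phenyl]propanedioate | O=C(Oc1c(Cl)cc(Cl)cc1Cl)C(C(=O)Oc1c(Cl)cc(Cl)cc1Cl)c1ccc(OCc2ccccc2)cc1 | intermediate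
6 | 2-(benzyloxy)-N-methoxy-N-methylacetamide | CON(C)C(=O)COCc1ccccc1 | starting material
7 | [4-(benzyloxy)phenyl]magnesium bromide (solution in THF) | Br[Mg]c1ccc(OCc2ccccc2)cc1 | starting material
8 | 2-(benzyloxy)-1-[4-(benzyloxy)phenyl]ethan-1-one | O=C(COCc1ccccc1)c1ccc(OCc2ccccc2)cc1 | intermediate
9 | 5-(benzyloxy)-3,6-bis[4-(benzyloxy)phenyl]-4-hydroxy-2H-pyran-2-one | O=C1OC(c2ccc(OCc3ccccc3)cc2)=C(OCc2ccccc2)C(O)=C1c1ccc(OCc2ccccc2)cc1 | intermediate
10 | 4,5-bis(benzyloxy)-3,6-bis[4-(benzyloxy)phenyl]-2H-pyran-2-one | O=C1OC(c2ccc(OCc3ccccc3)cc2)=C(OCc2ccccc2)C(OCc2ccccc2)=C1c1ccc(OCc2ccccc2)cc1 | intermediate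
11 | diethyl (hydroxymethyl)phosphonate | CCOP(=O)(CO)OCC | starting material
12 | diethyl [(methoxymethoxy)methyl]phosphonate | CCOP(=O)(COCOC)OCC | intermediate
13 | diethyl [lithio(methoxymethoxy)methyl]phosphonate (configurationally labile, not isolated) | [Li]C(OCOC)P(=O)(OCC)OCC | intermediate
14 | dilithium 2,3-bis(benzyloxy)-1,4-bis[4-(benzyloxy)phenyl]-6-(diethoxyphosphoryl)-6-(methoxymethoxy)hexa-1,3,5-triene-1,5-diolate (ring-opened dianion, central double bond cis as in the pyrone, not isolated) | [Li+].[Li+].CCOP(=O)(OCC)C(OCOC)=C([O-])/C(c1ccc(OCc2ccccc2)cc1)=C(OCc1ccccc1)\C(OCc1ccccc1)=C(/[O-])c1ccc(OCc2ccccc2)cc1 | intermediate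
15 | 3,4-bis(benzyloxy)-2,5-bis[4-(benzyloxy)phenyl]-6-(methoxymethoxy)phenol | Oc1c(OCOC)c(-c2ccc(OCc3ccccc3)cc2)c(OCc2ccccc2)c(OCc2ccccc2)c1-c1ccc(OCc2ccccc2)cc1 | intermediate
16 | 4,5-bis(benzyloxy)-3,6-bis[4-(benzyloxy)phenyl]benzene-1,2-diol | Oc1c(O)c(-c2ccc(OCc3ccccc3)cc2)c(OCc2ccccc2)c(OCc2ccccc2)c1-c1ccc(OCc2ccccc2)cc1 | intermediate
17 | 4,5-bis(benzyloxy)-3,6-bis[4-(benzyloxy)phenyl]-1,2-phenylene dibenzoate | O=C(Oc1c(OC(=O)c2ccccc2)c(-c2ccc(OCc3ccccc3)cc2)c(OCc2ccccc2)c(OCc2ccccc2)c1-c1ccc(OCc2ccccc2)cc1)c1ccccc1 | intermediate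
18 | 4,5-dihydroxy-3,6-bis(4-hydroxyphenyl)-1,2-phenylene dibenzoate | O=C(Oc1c(OC(=O)c2ccccc2)c(-c2ccc(O)cc2)c(O)c(O)c1-c1ccc(O)cc1)c1ccccc1 | target

**Step count**

Total: 10 steps. Longest linear sequence: 8 steps (1 → 3 → 5 → 9 → 10 → 15 → 16 → 17 → 18).

**Steps most likely to fail, with fallbacks**

1. Step 7. The carbanion may be diverted into 1,6-addition at C6 or into displacement of benzyloxide at C4. Alternatively the ring-opened dienolate may isomerise and stall without closing.

 The fallback takes the central ring from a preformed hexasubstituted benzene and attaches the outer rings by a double Suzuki–Miyaura coupling. It sets out from 7 and comes back to the route at 16.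
 - Grignard reagent 7 is treated with B(OMe)3 (THF, −78 °C, then aq. HCl) to give [4-(benzyloxy)phenyl]boronic acid F1.
 - Purchased 3,4-bis(benzyloxy)phenol is oxidised at its free ortho position with 2-iodoxybenzoic acid (DMF, rt) to 4,5-bis(benzyloxy)cyclohexa-3,5-diene-1,2-dione F2.
 - Aqueous Na2S2O4 in the same pot reduces this to 4,5-bis(benzyloxy)benzene-1,2-diol F3.
 - MOMCl and iPr2NEt in CH2Cl2 give 1,2-bis(benzyloxy)-4,5-bis(methoxymethoxy)benzene F4.
 - NBS (2.1 equiv, MeCN, 0 °C, dark) brominates the two remaining ring positions to 1,2-bis(benzyloxy)-3,6-dibromo-4,5-bis(methoxymethoxy)benzene F5.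
 - Coupling of F5 with F1 (2.5 equiv; Pd(OAc)2, SPhos, K3PO4, toluene/H2O, 100 °C) should give 1,2-bis(benzyloxy)-3,6-bis[4-(benzyloxy)phenyl]-4,5-bis(methoxymethoxy)benzene F6.
 - HCl in MeOH/THF under argon removes both MOM groups and gives 16.

2. Step 4. Benzyl groups may be lost thermally, or O-acylation and decomposition at 200 °C may outrun C-acylation of the weakly enolised ketone.

 The fallback builds the pyranone from an acyclic 3,5-dioxo ester at low temperature. It sets out from 1 and 6 and comes back at 9.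
 - Acid 1 is esterified (MeOH, cat. H2SO4) to methyl 2-[4-(benzyloxy)phenyl]acetate F7.
 - The lithium enolate of F7 (LiN(iPr)2, THF, −78 °C) is acylated with Weinreb amide 6 to methyl 4-(benzyloxy)-2-[4-(benzyloxy)phenyl]-3-oxobutanoate F8.
 - F8 is doubly deprotonated (LiN(iPr)2, 3 equiv, THF, −78 → 0 °C) and aroylated at C4 with methyl 4-(benzyloxy)benzoate (Harris-type γ-acylation) to methyl 4-(benzyloxy)-2,5-bis[4-(benzyloxy)phenyl]-3,5-dioxopentanoate F9.
 - DBU in refluxing toluene lactonises F9 with loss of methanol to 9.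

3. Step 8. The electron-rich catechol may autoxidise to the ortho-quinone during isolation or under the basic conditions of step 9.

 The fallback changes the order of events so that no free catechol is ever formed. It sets out from 15 and comes back at 17.
 - Phenol 15 is benzoylated (BzCl, Et3N, cat. DMAP, CH2Cl2) to 3,4-bis(benzyloxy)-2,5-bis[4-(benzyloxy)phenyl]-6-(methoxymethoxy)phenyl benzoate F10.
 - The MOM group is hydrolysed (6 M HCl, THF, 40 °C) to 3,4-bis(benzyloxy)-2,5-bis[4-(benzyloxy)phenyl]-6-hydroxyphenyl benzoate F11. Any benzoyl shift between the two neighbouring oxygens is degenerate.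
 - A second benzoylation under the same conditions gives 17.

**Further compounds**

F1 | step 7 | [4-(benzyloxy)phenyl]boronic acid | OB(O)c1ccc(OCc2ccccc2)cc1
F2 | step 7 | 4,5-bis(benzyloxy)cyclohexa-3,5-diene-1,2-dione | O=C1C=C(OCc2ccccc2)C(OCc2ccccc2)=CC1=O
F3 | step 7 | 4,5-bis(benzyloxy)benzene-1,2-diol | Oc1cc(OCc2ccccc2)c(OCc2ccccc2)cc1O
F4 | step 7 | 1,2-bis(benzyloxy)-4,5-bis(methoxymethoxy)benzene | COCOc1cc(OCc2ccccc2)c(OCc2ccccc2)cc1OCOC
F5 | step 7 | 1,2-bis(benzyloxy)-3,6-dibromo-4,5-bis(methoxymethoxy)benzene | COCOc1c(Br)c(OCc2ccccc2)c(OCc2ccccc2)c(Br)c1OCOC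
F6 | step 7 | 1,2-bis(benzyloxy)-3,6-bis[4-(benzyloxy)phenyl]-4,5-bis(methoxymethoxy)benzene | COCOc1c(OCOC)c(-c2ccc(OCc3ccccc3)cc2)c(OCc2ccccc2)c(OCc2ccccc2)c1-c1ccc(OCc2ccccc2)cc1
F7 | step 4 | methyl 2-[4-(benzyloxy)phenyl]acetate | COC(=O)Cc1ccc(OCc2ccccc2)cc1
F8 | step 4 | methyl 4-(benzyloxy)-2-[4-(benzyloxy)phenyl]-3-oxobutanoate (racemic, enolisable) | COC(=O)C(C(=O)COCc1ccccc1)c1ccc(OCc2ccccc2)cc1
F9 | step 4 | methyl 4-(benzyloxy)-2,5-bis[4-(benzyloxy)phenyl]-3,5-dioxopentanoate (mixture of enolisable stereoisomers) | COC(=O)C(c1ccc(OCc2ccccc2)cc1)C(=O)C(OCc1ccccc1)C(=O)c1ccc(OCc2ccccc2)cc1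
F10 | step 8 | 3,4-bis(benzyloxy)-2,5-bis[4-(benzyloxy)phenyl]-6-(methoxymethoxy)phenyl benzoate | O=C(Oc1c(OCOC)c(-c2ccc(OCc3ccccc3)cc2)c(OCc2ccccc2)c(OCc2ccccc2)c1-c1ccc(OCc2ccccc2)cc1)c1ccccc1
F11 | step 8 | 3,4-bis(benzyloxy)-2,5-bis[4-(benzyloxy)phenyl]-6-hydroxyphenyl benzoate | O=C(Oc1c(O)c(-c2ccc(OCc3ccccc3)cc2)c(OCc2ccccc2)c(OCc2ccccc2)c1-c1ccc(OCc2ccccc2)cc1)c1ccccc1
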